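The route rests on cutting the C2–C1' bond between ring C and ring B. The feature exploited is that this bond is flanked by the 3-oxygen on C3 of ring C and by C2' of ring B, whose substituent is the prenyl CH2. An ester from O3 to a carboxyl carbon on C2' therefore tethers the two halves. Precursor 18 is that ester: a C2-unsubstituted 3-acyloxychromone with ring A complete, carrying a 6-bromochromene-5-carbonyl unit. One palladium-catalysed C–H arylation forms C2–C1', closes a six-membered lactone and keeps the lactone carbon as C1 of the prenyl chain. Reduction and a Suzuki coupling then complete that chain.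

Key step: step 12

Remark: flavonol numbering is used (ring A C5–C8, ring C O1–C4, ring B C1'–C6'). The target has no stereocentre; the only stereogenic intermediate, epoxide 15, is racemic and loses both centres within its own step.

Step 1
Reactants: 1 2-bromo-4,5-dimethoxybenzaldehyde
Product: 2 2-bromo-4,5-dihydroxybenzaldehyde
Conditions: BBr3, CH2Cl2, −78 °C to rt; then H2O
Reagents that add atoms: none
Why: Lewis-acid ether cleavage, in which BBr3 binds each methoxy oxygen and bromide removes the methyl group by SN2, is a standard demethylation that aryl bromides and aryl aldehydes tolerate at low temperature.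

Step 2
Reactants: 2 2-bromo-4,5-dihydroxybenzaldehyde
Product: 3 2-bromo-5-hydroxy-4-(methoxymethoxy)benzaldehyde
Conditions: MOMCl (1 equiv), K2CO3 (1 equiv), acetone, 0 °C to rt
Reagents that add atoms: chloromethyl methyl ether, COCCl
Why: Williamson-type O-alkylation should go to the 4-OH, which is para to the formyl group and the more acidic phenol, so one equivalent of carbonate ionises it preferentially and the 5-OH stays free.

Step 3
Reactants: 3 2-bromo-5-hydroxy-4-(methoxymethoxy)benzaldehyde; 4 3-chloro-3-methylbut-1-yne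
Product: 5 2-bromo-4-(methoxymethoxy)-5-[(2-methylbut-3-yn-2-yl)oxy]benzaldehyde
Conditions: CuCl2·2H2O (cat.), DBU, MeCN, 0 °C to rt
Reagents that add atoms: none
Why: Copper-catalysed propargylic substitution of a tertiary propargyl chloride by a phenol is the usual way to make aryl 1,1-dimethylpropargyl ethers and needs only the one free phenol.

Step 4
Reactants: 5 2-bromo-4-(methoxymethoxy)-5-[(2-methylbut-3-yn-2-yl)oxy]benzaldehyde
Product: 6 6-bromo-8-(methoxymethoxy)-2,2-dimethyl-2H-chromene-5-carbaldehyde
Conditions: N,N-diethylaniline, 185 °C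
Reagents that add atoms: none
Why: Aryl propargyl ether Claisen rearrangement to the only unsubstituted ortho position, followed by 1,5-hydrogen shift and oxa-6π electrocyclisation, is the standard thermal route to 2,2-dimethyl-2H-chromenes.

Step 5
Reactants: 6 6-bromo-8-(methoxymethoxy)-2,2-dimethyl-2H-chromene-5-carbaldehyde
Product: 7 6-bromo-8-(methoxymethoxy)-2,2-dimethyl-2H-chromene-5-carboxylic acid
Conditions: NaClO2, NaH2PO4, 2-methylbut-2-ene, t-BuOH–H2O, rt
Reagents that add atoms: sodium chlorite, [Na+].[O-]Cl=O
Why: Pinnick oxidation converts the hindered aryl aldehyde into the acid under buffered conditions that spare the MOM acetal, the aryl bromide and the chromene alkene, with the scavenger alkene removing hypochlorous acid.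

Step 6
Reactants: 8 2,4,6-trihydroxyacetophenone; 9 prenyl bromide (1-bromo-3-methylbut-2-ene)
Product: 10 1-[2,6-dihydroxy-4-(3-methylbut-2-enyloxy)phenyl]ethanone
Conditions: K2CO3 (1 equiv), acetone, rt to 50 °C
Reagents that add atoms: none
Why: Williamson etherification should favour the 4-OH, the most acidic hydroxyl and the only one not chelated to the acetyl carbonyl.

Step 7
Reactants: 10 1-[2,6-dihydroxy-4-(3-methylbut-2-enyloxy)phenyl]ethanone
Product: 11 1-[2,4,6-trihydroxy-3-(2-methylbut-3-en-2-yl)phenyl]ethanone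
Conditions: N,N-diethylaniline, 190 °C, sealed tube, argon, short heating
Reagents that add atoms: none
Why: Aromatic Claisen rearrangement moves the prenyl group with allylic inversion to an ortho carbon as the 1,1-dimethylallyl group, and since both ortho positions are equivalent by symmetry and the para position carries the acetyl group only one product can form.

Step 8
Reactants: 11 1-[2,4,6-trihydroxy-3-(2-methylbut-3-en-2-yl)phenyl]ethanone
Product: 12 1-[2-hydroxy-4,6-bis(methoxymethoxy)-3-(2-methylbut-3-en-2-yl)phenyl]ethanone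
Conditions: MOMCl (2.2 equiv), K2CO3, acetone, 0 °C to rt
Reagents that add atoms: chloromethyl methyl ether, COCCl
Why: Williamson-type O-alkylation should take the 4-OH and the unhindered 6-OH, while the 2-OH, chelated to the carbonyl and shielded by the neighbouring quaternary carbon, stays free as the future O1.

Step 9
Reactants: 12 1-[2-hydroxy-4,6-bis(methoxymethoxy)-3-(2-methylbut-3-en-2-yl)phenyl]ethanone
Product: 14 5,7-bis(methoxymethoxy)-8-(2-methylbut-3-en-2-yl)-4H-chromen-4-one, via enaminone 13 (not isolated)
Conditions: Me2NCH(OMe)2, toluene, 95 °C; concentrate; then AcOH, toluene, 60 °C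
Reagents that add atoms: N,N-dimethylformamide dimethyl acetal, COC(OC)N(C)C
Why: In the enaminone route to chromones the methyl ketone condenses with the formamide acetal, and acid-promoted conjugate addition of the free 2-OH with loss of dimethylamine closes ring C with an unsubstituted C2–H.

Step 10
Reactants: 14 5,7-bis(methoxymethoxy)-8-(2-methylbut-3-en-2-yl)-4H-chromen-4-one
Product: 16 3-hydroxy-5,7-bis(methoxymethoxy)-8-(2-methylbut-3-en-2-yl)-4H-chromen-4-one, via epoxide 15 (not isolated)
Conditions: 30% H2O2, aq. NaOH (cat.), MeOH–THF, 0 °C; extract; then PPTS (cat.), CH2Cl2, rt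
Reagents that add atoms: hydrogen peroxide, OO
Why: Weitz–Scheffer epoxidation uses a nucleophilic oxidant that attacks only the electron-poor C2=C3 bond and not the vinyl group, and mild acid then opens the racemic cis-fused epoxide at the acetal carbon C2 so that loss of the C3 proton gives the 3-hydroxychromone and removes both stereocentres.

Step 11
Reactants: 7 6-bromo-8-(methoxymethoxy)-2,2-dimethyl-2H-chromene-5-carboxylic acid; 16 3-hydroxy-5,7-bis(methoxymethoxy)-8-(2-methylbut-3-en-2-yl)-4H-chromen-4-one
Product: 18 5,7-bis(methoxymethoxy)-8-(2-methylbut-3-en-2-yl)-4-oxo-4H-chromen-3-yl 6-bromo-8-(methoxymethoxy)-2,2-dimethyl-2H-chromene-5-carboxylate, via acid chloride 17 (not isolated)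
Conditions: 7, Me2C=C(Cl)NMe2, CH2Cl2, 0 °C to rt; then 16, Et3N, DMAP (cat.), 0 °C to rt
Reagents that add atoms: none
Why: Nucleophilic acyl substitution should work because the chloroenamine makes the acid chloride without acid that would cleave the MOM ether, and DMAP-catalysed acylation of the acidic 3-OH overcomes the hindrance of the doubly ortho-substituted aroyl group.

Step 12
Reactants: 18 5,7-bis(methoxymethoxy)-8-(2-methylbut-3-en-2-yl)-4-oxo-4H-chromen-3-yl 6-bromo-8-(methoxymethoxy)-2,2-dimethyl-2H-chromene-5-carboxylate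
Product: 19 lactone-bridged flavonol: chromone C2 bonded to C6 of the chromene (ring B C1'), O3 acylated by the chromene C5 carbonyl (on ring B C2'); ring A keeps 5,7-bis(methoxymethoxy) and 8-(2-methylbut-3-en-2-yl), ring B keeps the 8-(methoxymethoxy)-2,2-dimethylchromene
Conditions: Pd(OAc)2 (10 mol%), PCy3·HBF4 (20 mol%), KO2CCMe3 (3 equiv), degassed DMA, 110 °C, 0.01 M
Reagents that add atoms: none
Why: Zerovalent palladium, formed from Pd(OAc)2 and PCy3, inserts into the C1'–Br bond, pivalate bound to the resulting arylpalladium bromide removes the C2–H next to O1 by concerted metalation–deprotonation, and reductive elimination from the seven-membered palladacycle forms the C2–C1' bond. The closest known reaction type is the palladium-catalysed intramolecular direct arylation of aryl 2-halobenzoates to benzo[c]chromen-6-ones, here with the C2–H of a 3-acyloxychromone as the C–H partner. The single new ring, the six-membered lactone made of O3, the carbonyl carbon, C2', C1', C2 and C3, closes through the new C2–C1' biaryl bond, the ester tether holding C1' over C2 so that no other ring size is possible. No stereocentre is formed. The step needs site selectivity and chemoselectivity: the tether leaves C2–H as the only C–H within reach and it is also the most acidic C–H of the chromone, while high dilution suppresses intermolecular Heck reaction at the vinyl group and neither the vinyl group nor the chromene alkene can be reached intramolecularly.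

Step 13
Reactants: 19 lactone-bridged flavonol
Product: 20 3-hydroxy-2-[5-(hydroxymethyl)-8-(methoxymethoxy)-2,2-dimethyl-2H-chromen-6-yl]-5,7-bis(methoxymethoxy)-8-(2-methylbut-3-en-2-yl)-4H-chromen-4-one
Conditions: LiBH4, THF, 0 °C; then aq. NH4Cl
Reagents that add atoms: none
Why: Hydride reduction should select the lactone, an activated enol ester with a flavonol oxide as leaving group, over the C4 carbonyl, a vinylogous ester that is further deactivated once the 3-oxide is released.

Step 14
Reactants: 20 3-hydroxy-2-[5-(hydroxymethyl)-8-(methoxymethoxy)-2,2-dimethyl-2H-chromen-6-yl]-5,7-bis(methoxymethoxy)-8-(2-methylbut-3-en-2-yl)-4H-chromen-4-one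
Product: 21 2-[5-(hydroxymethyl)-8-(methoxymethoxy)-2,2-dimethyl-2H-chromen-6-yl]-3,5,7-tris(methoxymethoxy)-8-(2-methylbut-3-en-2-yl)-4H-chromen-4-one
Conditions: MOMCl (1.1 equiv), K2CO3, acetone, 0 °C to rt
Reagents that add atoms: chloromethyl methyl ether, COCCl
Why: Williamson-type O-alkylation should be selective because carbonate ionises only the acidic enolic 3-OH, so the neutral benzylic alcohol is not alkylated and the hydroxyl that could later attack the benzylic carbon is capped.

Step 15
Reactants: 21 2-[5-(hydroxymethyl)-8-(methoxymethoxy)-2,2-dimethyl-2H-chromen-6-yl]-3,5,7-tris(methoxymethoxy)-8-(2-methylbut-3-en-2-yl)-4H-chromen-4-one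
Product: 22 2-[5-(bromomethyl)-8-(methoxymethoxy)-2,2-dimethyl-2H-chromen-6-yl]-3,5,7-tris(methoxymethoxy)-8-(2-methylbut-3-en-2-yl)-4H-chromen-4-one
Conditions: CBr4, PPh3, CH2Cl2, 0 °C; used without storage
Reagents that add atoms: carbon tetrabromide, BrC(Br)(Br)Br
Why: The Appel reaction converts the primary benzylic alcohol into the bromide by SN2 under neutral conditions that spare the four MOM ethers and the three alkenes.

Step 16
Reactants: 22 2-[5-(bromomethyl)-8-(methoxymethoxy)-2,2-dimethyl-2H-chromen-6-yl]-3,5,7-tris(methoxymethoxy)-8-(2-methylbut-3-en-2-yl)-4H-chromen-4-one; 23 2-methylprop-1-enylboronic acid pinacol ester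
Product: 24 2-[8-(methoxymethoxy)-2,2-dimethyl-5-(3-methylbut-2-enyl)-2H-chromen-6-yl]-3,5,7-tris(methoxymethoxy)-8-(2-methylbut-3-en-2-yl)-4H-chromen-4-one
Conditions: PdCl2(dppf) (5 mol%), K2CO3, dioxane with a little H2O, 70 °C
Reagents that add atoms: none
Why: Suzuki–Miyaura coupling of a benzylic bromide with an alkenylboronate is a known sp3–sp2 variant that forms the ArCH2–CH=C bond of the prenyl group without moving the double bond.

Step 17
Reactants: 24 2-[8-(methoxymethoxy)-2,2-dimethyl-5-(3-methylbut-2-enyl)-2H-chromen-6-yl]-3,5,7-tris(methoxymethoxy)-8-(2-methylbut-3-en-2-yl)-4H-chromen-4-one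
Product: 25 Broussoflavonol D
Conditions: 3 M aq. HCl, MeOH, 50 °C
Reagents that add atoms: none
Why: Acid-catalysed acetal cleavage removes all four MOM groups at once, and mild acid should leave both side chains intact because the C2' prenyl group has no neighbouring hydroxyl and the C8 group could cyclise only through a secondary cation.

Compound list

1 | 2-bromo-4,5-dimethoxybenzaldehyde | COc1cc(Br)c(C=O)cc1OC | starting material
2 | 2-bromo-4,5-dihydroxybenzaldehyde | O=Cc1cc(O)c(O)cc1Br | intermediate
3 | 2-bromo-5-hydroxy-4-(methoxymethoxy)benzaldehyde | COCOc1cc(Br)c(C=O)cc1O | intermediate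
4 | 3-chloro-3-methylbut-1-yne | C#CC(C)(C)Cl | starting material
5 | 2-bromo-4-(methoxymethoxy)-5-[(2-methylbut-3-yn-2-yl)oxy]benzaldehyde | COCOc1cc(Br)c(C=O)cc1OC(C)(C)C#C | intermediate
6 | 6-bromo-8-(methoxymethoxy)-2,2-dimethyl-2H-chromene-5-carbaldehyde | COCOc1cc(Br)c(C=O)c2C=CC(C)(C)Oc12 | intermediate
7 | 6-bromo-8-(methoxymethoxy)-2,2-dimethyl-2H-chromene-5-carboxylic acid | COCOc1cc(Br)c(C(=O)O)c2C=CC(C)(C)Oc12 | intermediate
8 | 2,4,6-trihydroxyacetophenone | CC(=O)c1c(O)cc(O)cc1O | starting material
9 | prenyl bromide (1-bromo-3-methylbut-2-ene) | CC(C)=CCBr | starting material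
10 | 1-[2,6-dihydroxy-4-(3-methylbut-2-enyloxy)phenyl]ethanone | CC(=O)c1c(O)cc(OCC=C(C)C)cc1O | intermediate
11 | 1-[2,4,6-trihydroxy-3-(2-methylbut-3-en-2-yl)phenyl]ethanone | C=CC(C)(C)c1c(O)cc(O)c(C(C)=O)c1O | intermediate
12 | 1-[2-hydroxy-4,6-bis(methoxymethoxy)-3-(2-methylbut-3-en-2-yl)phenyl]ethanone | C=CC(C)(C)c1c(OCOC)cc(OCOC)c(C(C)=O)c1O | intermediate
13 | (E)-3-(dimethylamino)-1-[2-hydroxy-4,6-bis(methoxymethoxy)-3-(2-methylbut-3-en-2-yl)phenyl]prop-2-en-1-one (enaminone, formed in the flask) | C=CC(C)(C)c1c(OCOC)cc(OCOC)c(C(=O)/C=C/N(C)C)c1O | intermediate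
14 | 5,7-bis(methoxymethoxy)-8-(2-methylbut-3-en-2-yl)-4H-chromen-4-one | C=CC(C)(C)c1c(OCOC)cc(OCOC)c2c(=O)ccoc12 | intermediate
15 | 2,3-epoxy-5,7-bis(methoxymethoxy)-8-(2-methylbut-3-en-2-yl)chroman-4-one (cis-fused epoxide, racemic, one enantiomer drawn, formed in the flask) | C=CC(C)(C)c1c(OCOC)cc(OCOC)c2c1O[C@@H]1O[C@@H]1C2=O | intermediate
16 | 3-hydroxy-5,7-bis(methoxymethoxy)-8-(2-methylbut-3-en-2-yl)-4H-chromen-4-one | C=CC(C)(C)c1c(OCOC)cc(OCOC)c2c(=O)c(O)coc12 | intermediate
17 | 6-bromo-8-(methoxymethoxy)-2,2-dimethyl-2H-chromene-5-carbonyl chloride (formed in the flask) | COCOc1cc(Br)c(C(=O)Cl)c2C=CC(C)(C)Oc12 | intermediate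
18 | 5,7-bis(methoxymethoxy)-8-(2-methylbut-3-en-2-yl)-4-oxo-4H-chromen-3-yl 6-bromo-8-(methoxymethoxy)-2,2-dimethyl-2H-chromene-5-carboxylate | C=CC(C)(C)c1c(OCOC)cc(OCOC)c2c(=O)c(OC(=O)c3c(Br)cc(OCOC)c4c3C=CC(C)(C)O4)coc12 | intermediate
19 | lactone-bridged flavonol (C2–C1' bond formed; six-membered lactone from O3 to the carbonyl on C2') | C=CC(C)(C)c1c(OCOC)cc(OCOC)c2c(=O)c3oc(=O)c4c5c(c(OCOC)cc4c3oc12)OC(C)(C)C=C5 | intermediate
20 | 3-hydroxy-2-[5-(hydroxymethyl)-8-(methoxymethoxy)-2,2-dimethyl-2H-chromen-6-yl]-5,7-bis(methoxymethoxy)-8-(2-methylbut-3-en-2-yl)-4H-chromen-4-one | C=CC(C)(C)c1c(OCOC)cc(OCOC)c2c(=O)c(O)c(-c3cc(OCOC)c4c(c3CO)C=CC(C)(C)O4)oc12 | intermediate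
21 | 2-[5-(hydroxymethyl)-8-(methoxymethoxy)-2,2-dimethyl-2H-chromen-6-yl]-3,5,7-tris(methoxymethoxy)-8-(2-methylbut-3-en-2-yl)-4H-chromen-4-one | C=CC(C)(C)c1c(OCOC)cc(OCOC)c2c(=O)c(OCOC)c(-c3cc(OCOC)c4c(c3CO)C=CC(C)(C)O4)oc12 | intermediate
22 | 2-[5-(bromomethyl)-8-(methoxymethoxy)-2,2-dimethyl-2H-chromen-6-yl]-3,5,7-tris(methoxymethoxy)-8-(2-methylbut-3-en-2-yl)-4H-chromen-4-one | C=CC(C)(C)c1c(OCOC)cc(OCOC)c2c(=O)c(OCOC)c(-c3cc(OCOC)c4c(c3CBr)C=CC(C)(C)O4)oc12 | intermediate
23 | 2-methylprop-1-enylboronic acid pinacol ester | CC(C)=CB1OC(C)(C)C(C)(C)O1 | starting material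
24 | 2-[8-(methoxymethoxy)-2,2-dimethyl-5-(3-methylbut-2-enyl)-2H-chromen-6-yl]-3,5,7-tris(methoxymethoxy)-8-(2-methylbut-3-en-2-yl)-4H-chromen-4-one (tetra-MOM ether of the target) | C=CC(C)(C)c1c(OCOC)cc(OCOC)c2c(=O)c(OCOC)c(-c3cc(OCOC)c4c(c3CC=C(C)C)C=CC(C)(C)O4)oc12 | intermediate
25 | Broussoflavonol D: 3,5,7-trihydroxy-2-[8-hydroxy-2,2-dimethyl-5-(3-methylbut-2-enyl)-2H-chromen-6-yl]-8-(2-methylbut-3-en-2-yl)-4H-chromen-4-one | C=CC(C)(C)c1c(O)cc(O)c2c(=O)c(O)c(-c3cc(O)c4c(c3CC=C(C)C)C=CC(C)(C)O4)oc12 | target

Total step count: 17 (five steps to acid 7, five to chromone 16, seven from the esterification on).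
Longest linear sequence: 12 steps (steps 1–5 or steps 6–10, then steps 11–17).

Steps most likely to fail

Step 12. Palladation of C2–H may be slow next to the crowded arylpalladium centre, so that protodebromination, cleavage of the enol ester by pivalate or insertion into the vinyl group overtakes ring closure. The fallback separates C–H cleavage from C–C coupling and sets out from ester 18. Deprotonation at C2, its most acidic C–H, with (2,2,6,6-tetramethylpiperidin-1-yl)zinc chloride–lithium chloride (TMPZnCl·LiCl) in THF at 25 °C should give the C2-zincated ester F1, which is not isolated. Pd(OAc)2 and SPhos at 50 °C should then close the lactone by intramolecular Negishi coupling, and the route is rejoined at 19.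

Step 7. The rearranged phenol may react on at the temperature needed: a flanking hydroxyl can add to the new vinyl group to give a dihydrobenzofuran, or the side chain can isomerise by the abnormal Claisen pathway. The fallback runs the rearrangement on acylated material with trapping and sets out from 10. Heating with Ac2O and NaOAc in N,N-diethylaniline (sealed tube, 190 °C) should first acetylate the two chelated phenols to the diacetate F2. F2 then rearranges, and the phenol set free is acetylated at once to the triacetate F3. K2CO3 (cat.) in MeOH at 0 °C should remove the three acetates, and the route is rejoined at 11.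

Step 10. Hydroxide or hydroperoxide may add to C2 and open the pyranone ring faster than the epoxide closes, or the acid stage may remove the 5-O-MOM group. The fallback brings in the oxygen through a C3 halide and sets out from acetophenone 12. Enaminone 13 is made as in step 9 and treated with I2 and pyridine in CHCl3, where iodocyclisation should give the 3-iodochromone F4. Miyaura borylation (B2pin2, PdCl2(dppf), KOAc, dioxane, 80 °C) should give the chromone 3-boronate F5. Oxidation with 30% H2O2 and NaHCO3 in THF–water at 0 °C should give the 3-hydroxychromone, and the route is rejoined at 16.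

Further compounds

F1 | step 12 | C2-zincated ester: 18 with chlorozinc in place of the C2 hydrogen | C=CC(C)(C)c1c(OCOC)cc(OCOC)c2c(=O)c(OC(=O)c3c(Br)cc(OCOC)c4c3C=CC(C)(C)O4)c([Zn]Cl)oc12
F2 | step 7 | 2,6-diacetoxy-4-(3-methylbut-2-enyloxy)acetophenone | CC(=O)Oc1cc(OCC=C(C)C)cc(OC(C)=O)c1C(C)=O
F3 | step 7 | 2,4,6-triacetoxy-3-(2-methylbut-3-en-2-yl)acetophenone | C=CC(C)(C)c1c(OC(C)=O)cc(OC(C)=O)c(C(C)=O)c1OC(C)=O
F4 | step 10 | 3-iodo-5,7-bis(methoxymethoxy)-8-(2-methylbut-3-en-2-yl)-4H-chromen-4-one | C=CC(C)(C)c1c(OCOC)cc(OCOC)c2c(=O)c(I)coc12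
F5 | step 10 | 5,7-bis(methoxymethoxy)-8-(2-methylbut-3-en-2-yl)-3-(4,4,5,5-tetramethyl-1,3,2-dioxaborolan-2-yl)-4H-chromen-4-one | C=CC(C)(C)c1c(OCOC)cc(OCOC)c2c(=O)c(B3OC(C)(C)C(C)(C)O3)coc12
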